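(The constants belong to no real substance.)

Early in these runs target has to come through intermediate C, so we reckon how long that passage takes.

| flask | substrate | reagent | time |
|---|---|---|---|
| violet | 0.13 M (fed, over 8.0 min) | 0.900 equiv | 15 min |
| ochre | 0.13 M (fed, over 8.0 min) | 1.40 equiv | 15 min |
| grey | 0.13 M (fed, over 8.0 min) | 2.00 equiv | 15 min |

    substrate + reagent → side product (k1 = 0.600 L mol⁻¹ min⁻¹)
    substrate ⇌ intermediate A (K2 = 1.2, k2 = 0.570 min⁻¹)
    reagent + intermediate A ⇌ intermediate B (K3 = 2.5 L mol⁻¹, k3 = 0.452 L mol⁻¹ min⁻¹)
    intermediate A ⇌ intermediate C (K4 = 25, k4 = 0.00375 min⁻¹)
    reagent + intermediate C → target (k5 = 0.202 L mol⁻¹ min⁻¹)
    target ⇌ isomer of the product (K6 = 25, k6 = 0.0335 min⁻¹)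
    substrate ⇌ dormant form (K7 = 0.910, k7 = 0.115 min⁻¹)

- which of the two there is more of at the end, violet (target / side product)
- which of the two there is more of at the end, ochre (target / side product)
- which of the two there is more of at the end, grey (target / side product)
- final target, as a percentage of the substrate charged, in violet
- final target, as a percentage of the substrate charged, in ochre
- final target, as a percentage of the substrate charged, in grey

**Main route.** First take the main route and nothing else. The whole charge stands as intermediate A, turns into intermediate C at its forward constant, and reagent at its charged c(reagent) carries intermediate C on to target. Intermediate C then grows with time, and target with the square of time. Its share of the charge is half the square of time over a gate time. In violet that time is 106 min: the gate time, our induction time, is one over the square root of both forward constants times c(reagent). The feed is steady, so the average substrate arrives at mid-feed and its clock runs 11.0 min. Violet then gets 0.536%.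

**Resting pools.** Now add the equilibria. Step 7 by itself, forward rate only, gives substrate a half-life of 6.0 min, shorter than our clock, so we let the pool split by its constants. Intermediate B is counted as well. We take its ratio to intermediate A in violet as 0.29, the equilibrium constant of step 3 times c(reagent) at the start. Intermediate A then holds 34.7% of the pool, and violet falls to 0.186%.

**The rest.** Next comes the side reaction. Substrate is 32.2% of the pool without intermediate B. Over our clock, step by step, the violet pool keeps 78.0%. Reagent shrinks too, and we let this one factor stand for both, which gives 0.145%. Last, target leaks to its isomer, with a half-life of 21 min by the forward rate of step 6 by itself. We take the mean age of target made so late as 3.67 min, so 88.4% of it stays.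

**Our reckoning.** We commit to 0.128% in violet, 0.165% in ochre and 0.187% in grey. Taking the pool's loss as side product, the leader is side product in violet, side product in ochre and side product in grey.

**The forecast.** It gives 0.1%, 0.15% and 0.21%, with side product, side product and side product ahead. Its ground: “Target should therefore scale roughly with the free reagent left late in the run”. It stands lower than ours in violet and higher than ours in grey.

**The flasks.** Violet, ochre and grey end with 0.114%, 0.158% and 0.196% of target, against 21.1%, 30.0% and 38.7% of side product. Now take the neighbour, like ochre but with 0.840 equiv of reagent. From 106 min, its gate time is 110 min, and the same steps give 0.123% of target and 20.7% of side product. That flask holds 19.9% of side product and 0.107% of target.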